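The runs were computed with made-up constants; noise was put on by code.

The target in the flask we ask about stops rising near 67.3% of the starting material charged, and near 53.2% in the more dilute theta run.

| flask | starting material | second substrate | enzyme | remark |
|---|---|---|---|---|
| eta | 0.10 M | 0.50 equiv | 0.0061 mol% | the very flask that is asked about, followed so far |
| theta | 0.050 M | 0.50 equiv | 0.0061 mol% | run made earlier |
| flask | 0.10 M | 0.500 equiv | 0.0061 mol% |  |

- eta (time / h: target / %): 3.00: 50.1; 6.00: 65.7; 10.0: 67.3; 12.0: 66.9
- theta (time / h: target / %): 2.50: 35.9; 6.00: 51.2; 12.0: 53.2; 30.0: 52.5

(scatter of a reading: 0.3 percentage points)

* factor on the rate of making target when 50% of the starting material are converted if second substrate is charged twice over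
* factor on the rate when 50% of the starting material are converted if enzyme is charged at 6.0 × 10⁻⁴ mol% instead

- steps under discussion: starting material + enzyme <-> complex A; complex A -> enzyme + target; second substrate + enzyme <-> complex B; complex B -> enzyme + second product; starting material -> uncatalysed product; enzyme -> spent catalyst

We build this flask up one process at a time. With the enzyme round through complex A alone, the rate scales with the enzyme, so the smaller loading gives a factor of 0.0984. That round does not explain a reading that stops at 66.9%, however.

So we add the step from starting material to uncatalysed product. Plateau over remainder gives 2.02 in this flask and 1.11 in theta. This is the split, a selectivity factor: the rate of making target over the rate of making uncatalysed product, averaged over the run. The background ignores the enzyme while the target rate follows it, so at the smaller loading we reckon a split of 0.199, lower than here, and 50% conversion comes later.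

Next comes the step from enzyme to spent catalyst. A later 50% conversion meets less working enzyme, so we commit to a factor a little under 0.0984.

Last comes the second substrate, which both runs charge at the same equivalents, so the readings do not vary it. We commit to a factor near one as a judgement, assuming that this charge is turned over before 50% conversion.

The forecast, which differs from ours, gives 0.55 and 0.05 and says “the rate roughly halves”. The simulation gives 0.996 and 0.0715.

    starting material + enzyme ⇌ complex A (K = 120 M⁻¹, k = 1.90 × 10⁶ M⁻¹ h⁻¹)
    complex A → enzyme + target (k = 4000 h⁻¹)
    second substrate + enzyme ⇌ complex B (K = 260 M⁻¹, k = 2.10 × 10⁶ M⁻¹ h⁻¹)
    complex B → enzyme + second product (k = 2.80 × 10⁵ h⁻¹)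
    starting material → uncatalysed product (k = 0.140 h⁻¹)
    enzyme → spent catalyst (k = 0.900 h⁻¹)

In this flask at 50% conversion, target is made 2.36 times as fast as uncatalysed product, near the split of 2.02. At the smaller loading the background rate at that conversion is unchanged, so target is made there 0.169 times as fast as uncatalysed product. In this flask, doubling the second substrate leaves the rate at 50% conversion at a factor of 0.996, in part because complex B turns over. That step reaches the midpoint of its turnover by 0.566 h, earlier than 1.70 h, and with it taken away the apparent order in second substrate goes from −0.0045 to −0.65.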